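**Plan**
- Retrosynthesis: the C8–acyl bond is cut first (Friedel–Crafts), then together the lactone bond O1–C2 and the ring A bond C7–C8 (Claisen), then C4–C4a (carbene-catalysed Michael addition–lactonisation), leaving two achiral fragments.
- Enabling feature: ring A (C4a, C5, C6, C7, C8, C8a) is a phloroglucinol with oxygen on C5, C7 and C8a and with C4 on C4a. It therefore unfolds to a chain C7(=O)OMe–C6H2–C5(=O)–C4aH–C8a(=O)–C8H2 whose C4a carries C4, C3 and the C2 carboxyl.
- Strengthening: the C8 methylene carries a tert-butoxycarbonyl group, so the ring-closing nucleophile is a β-keto ester enolate and not a methyl ketone; the group leaves as CO2 in the acidic finish. The side chain is kept as a free carboxylate, which no enolate can attack.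
- Forward: 1 and 2 give 3 and then chain 4 (steps 1–2); annulation with 5 (through lactones 6 and 7) and hydrolysis give acid 8 (step 3); ring A and then the lactone ring close in step 4 (through 9 and 10) to give 11; acylation with 12 at C8 gives 13 (step 5).
- Stereochemistry: the single stereocentre C4 is set in step 3 by the chiral triazolium catalyst and carries no acidic hydrogen afterwards.

Key step: step 4

Assumption: the (5aS,10bR) antipode of 2-mesityl-5a,10b-dihydro-4H,6H-indeno[2,1-b][1,2,4]triazolo[4,3-d][1,4]oxazin-2-ium chloride is taken to direct the diketone to the face of the cinnamoyl azolium that gives the (4S) lactones; should the sense prove opposite, the mirror-image salt serves in its place.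

**Step 1**
Reactants: 1 2,2,6-trimethyl-4H-1,3-dioxin-4-one; 2 methyl malonyl chloride (methyl 3-chloro-3-oxopropanoate)
Product: 3 methyl 4-(2,2-dimethyl-4-oxo-4H-1,3-dioxin-6-yl)-3-oxobutanoate
Conditions: LiN(SiMe3)2 (2.1 equiv), 1 (2 equiv), THF, −78 °C; then 2 (1 equiv), −78 → −20 °C; aq. NH4Cl
Reagents that add atoms: none
Why: The lithium dienolate of 1 reacts at its exocyclic γ-carbon with the acid chloride (vinylogous Claisen acylation), and the more acidic product is held as its enolate by the second equivalent of dienolate, which should stop over-acylation.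

**Step 2**
Reactants: 3 methyl 4-(2,2-dimethyl-4-oxo-4H-1,3-dioxin-6-yl)-3-oxobutanoate
Product: 4 1-tert-butyl 7-methyl 3,5-dioxoheptanedioate
Conditions: t-BuOH (10 equiv), toluene, 110 °C (sealed tube), short heating
Reagents that add atoms: tert-butanol, CC(C)(C)O
Why: Above about 100 °C the dioxinone ring loses acetone in a retro-hetero-Diels–Alder reaction and the acylketene is trapped by tert-butanol, the standard route from dioxinones to tert-butyl β-keto esters, the alcohol being in excess to outpace closure of the ketene onto its own enol oxygen.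

**Step 3**
Reactants: 4 1-tert-butyl 7-methyl 3,5-dioxoheptanedioate; 5 (E)-cinnamaldehyde
Product: 8 1-tert-butyl 7-methyl 4-[(1R)-2-carboxy-1-phenylethyl]-3,5-dioxoheptanedioate, via enol lactone 6 (not isolated), via regioisomeric enol lactone 7 (not isolated)
Conditions: 4 (1.2 equiv), chiral triazolium chloride of the assumption (10 mol %), 3,3′,5,5′-tetra-tert-butyldiphenoquinone (1.1 equiv), i-Pr2NEt (20 mol %), toluene, rt; filter; then LiOH·H2O (3 equiv), THF–H2O, 0 °C, brief; 1 M HCl
Reagents that add atoms: lithium hydroxide monohydrate, [Li+].[OH-].O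
Why: Carbene and quinone turn 5 into an α,β-unsaturated acyl azolium, to whose β-carbon the central, most acidic and enolised methylene of 4 adds (Michael addition) on the face left open by the aminoindanol backbone, which sets C4, after which either enol oxygen closes the lactone and releases the carbene (oxidative carbene-catalysed annulation of enals with 1,3-diketones), and cold hydroxide then opens the activated enol ester of both regioisomers to the one acid 8.

**Step 4**
Reactants: 8 1-tert-butyl 7-methyl 4-[(1R)-2-carboxy-1-phenylethyl]-3,5-dioxoheptanedioate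
Product: 11 (4S)-5,7-dihydroxy-4-phenylchroman-2-one, via tert-butyl trihydroxybenzoate 9 (not isolated), via trihydroxyphenylpropanoic acid 10 (not isolated)
Conditions: NaOMe (5 equiv), MeOH, Ar, 0 °C → rt; evaporate; then CF3CO2H–CH2Cl2 (1:1), Et3SiH (3 equiv), 0 °C → rt
Reagents that add atoms: none
Why: Methoxide converts 8 into its carboxylate polyenolate, in which the methylene between C5=O and the tert-butyl ester (future C8, a β-keto ester enolate) attacks the methyl ester carbon (future C7) and expels methoxide, and the resulting cyclohexane-1,3,5-trione enolises irreversibly to the phloroglucinol 9. The closest known reaction type is the Claisen (Dieckmann-type) cyclisation of 3,5-dioxoheptanedioates to 2,4,6-trihydroxybenzoates, the ester counterpart of the polyketide Claisen aromatisation. Ring A closes in a 6-(enolendo)-exo-trig Claisen mode; in CF3CO2H the tert-butyl ester is cleaved, the 2,4,6-trihydroxybenzoic acid loses CO2 by ipso protonation to give 10, and the lactone ring closes by 6-exo-trig attack of a phenol on the side-chain carboxyl. No stereocentre is formed, and C4, which has no acidic hydrogen and sits next to a carboxylate that methoxide cannot enolise, should keep the configuration set in step 3. The step needs C–C closure onto the methyl ester in preference to O-closure to a 4-hydroxy-2-pyranone, attack on the tert-butyl ester and retro-Claisen cleavage of the diketone; the doubly stabilised carbanion, the more electrophilic methyl ester, the inert carboxylate side chain, the reversibility of O-closure under methoxide and the irreversible aromatisation should secure this, and the lactone regiochemistry is degenerate because both phenols flanking C4a are equivalent once CO2 is lost. Et3SiH traps the tert-butyl cation before it can alkylate the electron-rich ring.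

**Step 5**
Reactants: 11 (4S)-5,7-dihydroxy-4-phenylchroman-2-one; 12 3-(4-methoxyphenyl)propanoic acid
Product: 13 (4S)-5,7-dihydroxy-8-[3-(4-methoxyphenyl)propanoyl]-4-phenylchroman-2-one (target)
Conditions: 12 (1.2 equiv), BF3·OEt2 (excess), 70 °C; then H2O–MeOH, rt; chromatography to remove any C6 isomer
Reagents that add atoms: none
Why: BF3·OEt2 converts the acid into an acylating acyloxyboron species that should attack ring A at C8 (Friedel–Crafts acylation), the position para to the 5-hydroxyl and ortho to the 7-hydroxyl, which then chelates the new ketone, rather than at the more crowded C6 between two hydroxyls, while the less nucleophilic anisole ring, the lactone and the non-enolisable C4 stereocentre are left alone.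

**Compound list**
1 | 2,2,6-trimethyl-4H-1,3-dioxin-4-one | CC1=CC(=O)OC(C)(C)O1 | starting material
2 | methyl malonyl chloride (methyl 3-chloro-3-oxopropanoate) | COC(=O)CC(=O)Cl | starting material
3 | methyl 4-(2,2-dimethyl-4-oxo-4H-1,3-dioxin-6-yl)-3-oxobutanoate | COC(=O)CC(=O)CC1=CC(=O)OC(C)(C)O1 | intermediate
4 | 1-tert-butyl 7-methyl 3,5-dioxoheptanedioate | COC(=O)CC(=O)CC(=O)CC(=O)OC(C)(C)C | intermediate
5 | (E)-cinnamaldehyde | O=C/C=C/c1ccccc1 | starting material
6 | methyl 3-[(4S)-6-(2-tert-butoxy-2-oxoethyl)-2-oxo-4-phenyl-3,4-dihydro-2H-pyran-5-yl]-3-oxopropanoate | COC(=O)CC(=O)C1=C(CC(=O)OC(C)(C)C)OC(=O)C[C@H]1c1ccccc1 | intermediate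
7 | tert-butyl 3-[(4S)-6-(2-methoxy-2-oxoethyl)-2-oxo-4-phenyl-3,4-dihydro-2H-pyran-5-yl]-3-oxopropanoate | CC(C)(C)OC(=O)CC(=O)C1=C(CC(=O)OC)OC(=O)C[C@H]1c1ccccc1 | intermediate
8 | 1-tert-butyl 7-methyl 4-[(1R)-2-carboxy-1-phenylethyl]-3,5-dioxoheptanedioate (C4 epimers and enol forms) | COC(=O)CC(=O)C(C(=O)CC(=O)OC(C)(C)C)[C@@H](CC(=O)O)c1ccccc1 | intermediate
9 | tert-butyl 3-[(1S)-2-carboxy-1-phenylethyl]-2,4,6-trihydroxybenzoate | CC(C)(C)OC(=O)c1c(O)cc(O)c([C@@H](CC(=O)O)c2ccccc2)c1O | intermediate
10 | (3S)-3-phenyl-3-(2,4,6-trihydroxyphenyl)propanoic acid | OC(=O)C[C@@H](c1ccccc1)c1c(O)cc(O)cc1O | intermediate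
11 | (4S)-5,7-dihydroxy-4-phenylchroman-2-one | Oc1cc(O)c2c(c1)OC(=O)C[C@H]2c1ccccc1 | intermediate
12 | 3-(4-methoxyphenyl)propanoic acid | COc1ccc(CCC(=O)O)cc1 | starting material
13 | (4S)-5,7-dihydroxy-8-[3-(4-methoxyphenyl)propanoyl]-4-phenylchroman-2-one | COc1ccc(CCC(=O)c2c(O)cc(O)c3c2OC(=O)C[C@H]3c2ccccc2)cc1 | target

**Step count and risks**
Total step count: 5. Longest linear sequence: 5 steps (1 → 3 → 4 → 8 → 11 → 13).

Steps most likely to fail:

1. Step 3. The donor may add through an ester-flanked methylene instead of the central one, may condense with itself under base before it meets the acyl azolium, or the facial control may be insufficient. Fallback, from 4 and 5 back to 8: the conjugate addition is run through the neutral enol under iminium activation. The matching antipode of α,α-diphenylprolinol trimethylsilyl ether with benzoic acid in toluene should give 1-tert-butyl 7-methyl 3,5-dioxo-4-[(1R)-3-oxo-1-phenylpropyl]heptanedioate F1 (present largely as its cyclic hemiacetals). A Pinnick oxidation of F1 (NaClO2, NaH2PO4, 2-methyl-2-butene, t-BuOH–H2O) returns the route to 8.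

2. Step 4. Methoxide may fragment the 2-substituted 1,3-diketone (retro-Claisen), or closure through oxygen may outrun the carbon–carbon closure. Fallback, from 3 and 5 back to 9: ring A is closed through the neighbouring ring bond (C8–C8a) of an isomeric chain whose 1,3-diketone is unsubstituted, fully enolised and so resistant to cleavage. The annulation of step 3 is run on 3, which reacts at its ester-flanked methylene (the usual site for a β-keto ester), to give methyl (4S)-6-[(2,2-dimethyl-4-oxo-4H-1,3-dioxin-6-yl)methyl]-2-oxo-4-phenyl-3,4-dihydro-2H-pyran-5-carboxylate F2. Heating with tert-butanol converts the dioxinone into methyl (4S)-6-(4-tert-butoxy-2,4-dioxobutyl)-2-oxo-4-phenyl-3,4-dihydro-2H-pyran-5-carboxylate F3. Cold LiOH opens the enol lactone to 7-tert-butyl 1-methyl 2-[(1R)-2-carboxy-1-phenylethyl]-3,5-dioxoheptanedioate F4, and NaOMe closes the ester-activated methylene of F4 onto the methyl ester to give 9, which goes through the acid stage of step 4 to 11.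

3. Step 5. Attack at C6 may compete; configuration may erode through reversible acid-induced cleavage of the C4–C4a bond at the temperature the BF3-promoted acylation needs; and opening and re-closure of the lactone through the other phenol would shift the acyl group formally to C6. Fallback, from 11 back to 13: a Houben–Hoesch reaction with 3-(4-methoxyphenyl)propanenitrile (HCl gas, ZnCl2, Et2O, 0 °C) should give (4S)-5,7-dihydroxy-8-[1-iminio-3-(4-methoxyphenyl)propyl]-4-phenylchroman-2-one chloride F5 without heating in a strong Lewis acid. Hydrolysis of F5 in weakly acidic water at ambient temperature gives 13.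

**Further compounds**
F1 | step 3 | 1-tert-butyl 7-methyl 3,5-dioxo-4-[(1R)-3-oxo-1-phenylpropyl]heptanedioate | COC(=O)CC(=O)C(C(=O)CC(=O)OC(C)(C)C)[C@@H](CC=O)c1ccccc1
F2 | step 4 | methyl (4S)-6-[(2,2-dimethyl-4-oxo-4H-1,3-dioxin-6-yl)methyl]-2-oxo-4-phenyl-3,4-dihydro-2H-pyran-5-carboxylate | COC(=O)C1=C(CC2=CC(=O)OC(C)(C)O2)OC(=O)C[C@H]1c1ccccc1
F3 | step 4 | methyl (4S)-6-(4-tert-butoxy-2,4-dioxobutyl)-2-oxo-4-phenyl-3,4-dihydro-2H-pyran-5-carboxylate | COC(=O)C1=C(CC(=O)CC(=O)OC(C)(C)C)OC(=O)C[C@H]1c1ccccc1
F4 | step 4 | 7-tert-butyl 1-methyl 2-[(1R)-2-carboxy-1-phenylethyl]-3,5-dioxoheptanedioate | COC(=O)C(C(=O)CC(=O)CC(=O)OC(C)(C)C)[C@@H](CC(=O)O)c1ccccc1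
F5 | step 5 | (4S)-5,7-dihydroxy-8-[1-iminio-3-(4-methoxyphenyl)propyl]-4-phenylchroman-2-one chloride | COc1ccc(CCC(=[NH2+])c2c(O)cc(O)c3c2OC(=O)C[C@H]3c2ccccc2)cc1.[Cl-]
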